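**Retrosynthetic overview**
1. The target acid comes from its 2,4-di-O-benzyl ether by neutral hydrogenolysis. That ether comes from the methyl ester by saponification, and the ester from methyl 2,4-dihydroxy-5-methyl-6-(13-methyltetradecyl)benzoate.
2. The arene is the only ring. It is made by aromatising a cyclohexane-1,3-dione ester.
3. That ring is built from dimethyl malonate and (E)-3,17-dimethyloctadec-3-en-2-one. An intermolecular Michael addition forms C1–C6, and a Dieckmann/Claisen closure in the same flask forms C2–C3.
4. The enone comes from a Wittig reaction of 14-methylpentadecanal with Ph3P=C(CH3)C(O)CH3.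
5. The aldehyde comes from a Cu-catalysed coupling of THP-protected 11-bromoundecan-1-ol with isopentylmagnesium bromide.

**Assumption:** the target has no stereocentre and is achiral, so no enantiocontrol is needed. The side chain is read as 13-methyltetradecyl, that is (CH2)12CH(CH3)2. The transient stereocentres in 2, 5, 8, 9, 13, 14 and 15 are racemic or mixed, and all of them are removed later.

**Step 1**
Reactants: 1 11-bromoundecan-1-ol
Product: 2 2-[(11-bromoundecyl)oxy]tetrahydro-2H-pyran (racemic acetal)
Conditions: DHP (1.3 equiv), PPTS (5 mol%), CH2Cl2, rt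
Reagents that add atoms: 3,4-dihydro-2H-pyran, C1=COCCC1
Why: Acid-catalysed addition of the alcohol to the enol ether (THP protection) removes the acidic OH before the Grignard step, and the new acetal centre is racemic and is lost in step 3.

**Step 2**
Reactants: 2 2-[(11-bromoundecyl)oxy]tetrahydro-2H-pyran; 3 1-bromo-3-methylbutane
Product: 5 2-[(14-methylpentadecyl)oxy]tetrahydro-2H-pyran, via isopentylmagnesium bromide 4 (not isolated)
Conditions: 3 (1.6 equiv), Mg, THF, reflux; then 2, Li2CuCl4 (5 mol%), THF, −10 °C to rt
Reagents that add atoms: none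
Why: The Kochi–Tamura copper-catalysed sp3–sp3 cross-coupling of a primary alkyl Grignard reagent with a primary bromide is high-yielding, and the THP ether is inert to it.

**Step 3**
Reactants: 5 2-[(14-methylpentadecyl)oxy]tetrahydro-2H-pyran
Product: 6 14-methylpentadecan-1-ol
Conditions: p-TsOH·H2O (5 mol%), MeOH/THF, 40 °C
Reagents that add atoms: none
Why: Acid-catalysed transacetalisation to methanol frees the primary alcohol, and nothing else in the molecule is acid-sensitive.

**Step 4**
Reactants: 6 14-methylpentadecan-1-ol
Product: 7 14-methylpentadecanal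
Conditions: TEMPO (10 mol%), PhI(OAc)2 (1.1 equiv), CH2Cl2, rt
Reagents that add atoms: none
Why: The oxoammonium-mediated TEMPO/PhI(OAc)2 oxidation of a primary alcohol stops cleanly at the aldehyde in the absence of water.

**Step 5**
Reactants: 8 3-chlorobutan-2-one (racemic)
Product: 9 (3-oxobutan-2-yl)triphenylphosphonium chloride (racemic)
Conditions: PPh3 (1.0 equiv), toluene, reflux, 24–48 h, filter the salt
Reagents that add atoms: triphenylphosphine, c1ccc(cc1)P(c1ccccc1)c1ccccc1
Why: SN2 quaternisation of PPh3 by the activated α-chloro ketone gives a salt that precipitates from toluene and is collected pure.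

**Step 6**
Reactants: 9 (3-oxobutan-2-yl)triphenylphosphonium chloride
Product: 10 3-(triphenyl-λ5-phosphanylidene)butan-2-one
Conditions: 2 M aq NaOH, CH2Cl2, rt
Reagents that add atoms: none
Why: The α-proton of the acylphosphonium salt is acidic enough for aqueous hydroxide, which gives a stabilised ylide that can be isolated and stored.

**Step 7**
Reactants: 7 14-methylpentadecanal; 10 3-(triphenyl-λ5-phosphanylidene)butan-2-one
Product: 11 (E)-3,17-dimethyloctadec-3-en-2-one
Conditions: 10 (1.3 equiv), toluene, reflux, 24 h
Reagents that add atoms: none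
Why: The Wittig olefination of an unhindered aliphatic aldehyde with a stabilised acyl ylide gives the E-trisubstituted enone, and any Z isomer is harmless because the alkene geometry is lost in step 8.

**Step 8 (key step)**
Reactants: 11 (E)-3,17-dimethyloctadec-3-en-2-one; 12 dimethyl malonate
Product: 14 methyl 2-hydroxy-5-methyl-6-(13-methyltetradecyl)-4-oxocyclohex-2-ene-1-carboxylate (diastereomer mixture, enol form of the 2,4-dione), via Michael adduct 13 (not isolated)
Conditions: 12 (1.3 equiv), NaOMe (1.2 equiv), MeOH (THF co-solvent), reflux, 16 h; then aq HCl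
Reagents that add atoms: none
Why: The intermolecular Michael addition of sodiomalonate to the enone is followed by Dieckmann-type Claisen attack of the methyl-ketone enolate on one ester, the irreversible formation of the β-diketone enolate pulls both equilibria forward, and the three new stereocentres form as a mixture that is erased in step 9.

**Step 9**
Reactants: 14 methyl 2-hydroxy-5-methyl-6-(13-methyltetradecyl)-4-oxocyclohex-2-ene-1-carboxylate
Product: 16 methyl 2,4-dihydroxy-5-methyl-6-(13-methyltetradecyl)benzoate, via 3-bromo enol 15 (not isolated)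
Conditions: Br2 (1.0 equiv), DMF, 0 °C, 1 h; then 80 °C, 12 h
Reagents that add atoms: none
Why: In this bromination–dehydrobromination aromatisation the enol is brominated in the cold, heating then causes an HBr-mediated bromine shift and loss of HBr, and the resulting dienone tautomerises to the resorcylate, while holding at 80 °C keeps the ester in place.

**Step 10**
Reactants: 16 methyl 2,4-dihydroxy-5-methyl-6-(13-methyltetradecyl)benzoate
Product: 17 methyl 2,4-bis(benzyloxy)-5-methyl-6-(13-methyltetradecyl)benzoate
Conditions: BnBr (3 equiv), K2CO3 (4 equiv), DMF, 65 °C, 16 h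
Reagents that add atoms: benzyl bromide, BrCc1ccccc1
Why: A Williamson ether synthesis in DMF alkylates both phenols, including the hydrogen-bonded 2-OH, and masks the resorcinol so that the later acid cannot decarboxylate under hot base.

**Step 11**
Reactants: 17 methyl 2,4-bis(benzyloxy)-5-methyl-6-(13-methyltetradecyl)benzoate
Product: 18 2,4-bis(benzyloxy)-5-methyl-6-(13-methyltetradecyl)benzoic acid
Conditions: KOH (10 equiv), DMSO/H2O (5:1), 105 °C, 16 h; then aq HCl to pH 2
Reagents that add atoms: potassium hydroxide, [K+].[OH-]
Why: Saponification with poorly solvated hydroxide in aqueous DMSO overcomes the di-ortho hindrance of the ester, and the benzyl ethers and the alkyl chain are inert to base.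

**Step 12**
Reactants: 18 2,4-bis(benzyloxy)-5-methyl-6-(13-methyltetradecyl)benzoic acid
Product: 19 2,4-dihydroxy-5-methyl-6-(13-methyltetradecyl)benzoic acid (target, achiral)
Conditions: H2 (1 atm), 10% Pd/C, EtOAc, rt; concentrate below 30 °C
Reagents that add atoms: none
Why: Catalytic hydrogenolysis removes both benzyl ethers under neutral conditions at room temperature, so the decarboxylation-prone resorcylic acid sees neither heat, acid nor base.

**Compound list**
1 | 11-bromoundecan-1-ol | OCCCCCCCCCCCBr | starting material
2 | 2-[(11-bromoundecyl)oxy]tetrahydro-2H-pyran (racemic) | BrCCCCCCCCCCCOC1CCCCO1 | intermediate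
3 | 1-bromo-3-methylbutane | CC(C)CCBr | starting material
4 | isopentylmagnesium bromide (not isolated) | CC(C)CC[Mg]Br | intermediate
5 | 2-[(14-methylpentadecyl)oxy]tetrahydro-2H-pyran (racemic) | CC(C)CCCCCCCCCCCCCOC1CCCCO1 | intermediate
6 | 14-methylpentadecan-1-ol | CC(C)CCCCCCCCCCCCCO | intermediate
7 | 14-methylpentadecanal | CC(C)CCCCCCCCCCCCC=O | intermediate
8 | 3-chlorobutan-2-one (racemic) | CC(=O)C(C)Cl | starting material
9 | (3-oxobutan-2-yl)triphenylphosphonium chloride (racemic) | CC(=O)C(C)[P+](c1ccccc1)(c1ccccc1)c1ccccc1.[Cl-] | intermediate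
10 | 3-(triphenyl-λ5-phosphanylidene)butan-2-one | CC(=O)C(C)=P(c1ccccc1)(c1ccccc1)c1ccccc1 | intermediate
11 | (E)-3,17-dimethyloctadec-3-en-2-one | CC(=O)/C(C)=C/CCCCCCCCCCCCC(C)C | intermediate
12 | dimethyl malonate | COC(=O)CC(=O)OC | starting material
13 | dimethyl 2-(3,17-dimethyl-2-oxooctadecan-4-yl)propanedioate (Michael adduct, diastereomer mixture, not isolated) | COC(=O)C(C(=O)OC)C(CCCCCCCCCCCCC(C)C)C(C)C(C)=O | intermediate
14 | methyl 2-hydroxy-5-methyl-6-(13-methyltetradecyl)-4-oxocyclohex-2-ene-1-carboxylate (diastereomer mixture) | COC(=O)C1C(O)=CC(=O)C(C)C1CCCCCCCCCCCCC(C)C | intermediate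
15 | methyl 3-bromo-2-hydroxy-5-methyl-6-(13-methyltetradecyl)-4-oxocyclohex-2-ene-1-carboxylate (not isolated) | COC(=O)C1C(O)=C(Br)C(=O)C(C)C1CCCCCCCCCCCCC(C)C | intermediate
16 | methyl 2,4-dihydroxy-5-methyl-6-(13-methyltetradecyl)benzoate | COC(=O)c1c(O)cc(O)c(C)c1CCCCCCCCCCCCC(C)C | intermediate
17 | methyl 2,4-bis(benzyloxy)-5-methyl-6-(13-methyltetradecyl)benzoate | COC(=O)c1c(OCc2ccccc2)cc(OCc2ccccc2)c(C)c1CCCCCCCCCCCCC(C)C | intermediate
18 | 2,4-bis(benzyloxy)-5-methyl-6-(13-methyltetradecyl)benzoic acid | OC(=O)c1c(OCc2ccccc2)cc(OCc2ccccc2)c(C)c1CCCCCCCCCCCCC(C)C | intermediate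
19 | 2,4-dihydroxy-5-methyl-6-(13-methyltetradecyl)benzoic acid | Cc1c(O)cc(O)c(C(=O)O)c1CCCCCCCCCCCCC(C)C | target

**Total step count:** 12.
**Longest linear sequence:** 10 (steps 1–4 and 7–12). Steps 5 and 6 form the side branch.

**Three steps most likely to fail**

**Step 8.** The α-methyl, β-alkyl enone is a sluggish Michael acceptor, so retro-Michael reaction may win.
The fallback sets out from 7 and comes back at 13.
- Aldehyde 7 is condensed with dimethyl malonate 12 in a Knoevenagel reaction (piperidine/AcOH cat., toluene, Dean–Stark). This gives dimethyl 2-(14-methylpentadecylidene)propanedioate F1.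
- F1 is a doubly activated acceptor. It takes up commercial (but-2-en-2-yloxy)trimethylsilane in a TiCl4-promoted Mukaiyama–Michael addition (CH2Cl2, −78 °C).
- This forms the C5–C6 bond instead of C1–C6 and delivers 13, which is now isolated.
- NaOMe/MeOH then closes 13 to 14 as in the main route.

**Step 9.** One equivalent of Br2 may give a mixture of unreacted dione, resorcylate and ring-brominated resorcylate.
The fallback sets out from 14 and comes back at 16.
- Over-oxidation is accepted on purpose. Br2 (2.1 equiv) in AcOH, rt to 60 °C, aromatises the ring and brominates the only free ring position.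
- The product is methyl 3-bromo-2,4-dihydroxy-5-methyl-6-(13-methyltetradecyl)benzoate F2, a single crystalline compound.
- Reductive debromination (H2, 10% Pd/C, NaOAc, MeOH/EtOAc, rt) then returns 16.

**Step 11.** The ester lies between OBn and a buttressed long alkyl group and may resist hydroxide.
The fallback sets out from 17 and comes back at 18. It replaces acyl substitution by a redox detour.
- LiAlH4 in refluxing THF reduces 17 to [2,4-bis(benzyloxy)-5-methyl-6-(13-methyltetradecyl)phenyl]methanol F3.
- MnO2 in CH2Cl2 oxidises the benzylic alcohol to 2,4-bis(benzyloxy)-5-methyl-6-(13-methyltetradecyl)benzaldehyde F4.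
- Pinnick oxidation (NaClO2, NaH2PO4, 2-methylbut-2-ene, t-BuOH/H2O) then gives 18.

**Further compounds**
F1 | step 8 | dimethyl 2-(14-methylpentadecylidene)propanedioate | COC(=O)C(=CCCCCCCCCCCCCC(C)C)C(=O)OC
F2 | step 9 | methyl 3-bromo-2,4-dihydroxy-5-methyl-6-(13-methyltetradecyl)benzoate | COC(=O)c1c(O)c(Br)c(O)c(C)c1CCCCCCCCCCCCC(C)C
F3 | step 11 | [2,4-bis(benzyloxy)-5-methyl-6-(13-methyltetradecyl)phenyl]methanol | OCc1c(OCc2ccccc2)cc(OCc2ccccc2)c(C)c1CCCCCCCCCCCCC(C)C
F4 | step 11 | 2,4-bis(benzyloxy)-5-methyl-6-(13-methyltetradecyl)benzaldehyde | O=Cc1c(OCc2ccccc2)cc(OCc2ccccc2)c(C)c1CCCCCCCCCCCCC(C)C
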